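**Retrosynthetic overview**
1. The 1,1-dimethylallyl group on ring A comes last, from an aromatic Claisen rearrangement of the 4'-O-prenyl ether. Ring A itself is bought as 4-bromoresorcinol.
2. The bridge bond C3–C1' comes from a B-alkyl Suzuki coupling of a 6-allylchroman-8-ol with 2-bromo-5-(prenyloxy)phenol.
3. Key disconnection: benzene ring B and the dimethylpyran ring are opened together to a 2,3,4-trisubstituted furan bearing a tert-alkyl ethynyl ether. In the forward gold-catalysed furan–yne isomerisation, the furan O becomes 8-OH and the two ynol-ether carbons become C8 and C8a.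
4. The furan comes from a (Z)-2-en-4-yn-1-ol, made by Sonogashira coupling of 2-methylpent-4-yn-2-ol with a (Z)-iodoalkenol. The iodoalkenol comes from anti-allylmagnesiation/iodination of prenylated propargyl alcohol.
5. Ring order: ring A purchased, then a sacrificial furan, then ring B and the pyran ring in one operation.

Assumption: the target SMILES has no stereocentre and no stereogenic double bond. Kazinol D is therefore achiral, and only the Z geometry of the acyclic intermediates has to be controlled.

**Step 1**
Reactants: 1 prop-2-yn-1-ol; 2 prenyl bromide (1-bromo-3-methylbut-2-ene)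
Product: 3 6-methylhept-5-en-2-yn-1-ol
Conditions: CuI (10 mol %), K2CO3, n-Bu4NCl (cat.), DMF, rt
Reagents that add atoms: none
Why: This Cu(I)-catalysed allylation of a terminal alkyne (Jeffery-type copper acetylide coupling) selects C–H over O–H under carbonate base and gives the linear skipped enyne, because the acetylide attacks the unhindered primary end of 2.

**Step 2**
Reactants: 3 6-methylhept-5-en-2-yn-1-ol; 4 allylmagnesium bromide (3 equiv)
Product: 6 (Z)-2-allyl-3-iodo-6-methylhepta-2,5-dien-1-ol, via bromomagnesium (Z)-2-allyl-3-(bromomagnesio)-6-methylhepta-2,5-dien-1-olate 5 (not isolated)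
Conditions: CuI (10 mol %), Et2O, 0 °C → rt; then I2, THF, −40 → 0 °C; H2O/aq Na2S2O3
Reagents that add atoms: iodine, II
Why: Alkoxide-directed, Cu-catalysed anti-carbomagnesiation of a propargylic alcohol (Duboudin–Jousseaume/Fallis type) puts allyl on C2 and Mg on C3 inside an O–Mg chelate, so iodinolysis with retention fixes the tetrasubstituted alkene as Z (I cis to CH2OH), the geometry needed for furan closure.

**Step 3**
Reactants: 6 (Z)-2-allyl-3-iodo-6-methylhepta-2,5-dien-1-ol; 7 2-methylpent-4-yn-2-ol
Product: 9 4-[4-allyl-3-(3-methylbut-2-enyl)furan-2-yl]-2-methylbutan-2-ol, via (Z)-2-allyl-7-methyl-3-(3-methylbut-2-enyl)oct-2-en-4-yne-1,7-diol 8 (not isolated)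
Conditions: PdCl2(PPh3)2 (3 mol %), CuI (6 mol %), Et2NH, rt; filter, concentrate; then AgNO3/SiO2 (10 mol % Ag), hexane, rt, dark
Reagents that add atoms: none
Why: Sonogashira coupling keeps the Z geometry, and the (Z)-enynol 8 then undergoes Ag(I)-catalysed 5-exo-dig hydroalkoxylation/aromatisation (Marshall furan synthesis) through the pre-organised primary allylic OH faster than the hindered tertiary OH can close 5-endo, which turns the alkyne carbons into furan C2 and the first side-chain CH2.

**Step 4**
Reactants: 9 furan alcohol; 10 trichloroethylene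
Product: 13 4-allyl-2-[3-(ethynyloxy)-3-methylbutyl]-3-(3-methylbut-2-enyl)furan, via 4-allyl-2-{3-[(E)-1,2-dichlorovinyloxy]-3-methylbutyl}-3-(3-methylbut-2-enyl)furan 11 (not isolated), via lithium 2-{[4-(4-allyl-3-prenylfuran-2-yl)-2-methylbutan-2-yl]oxy}ethynide 12 (not isolated)
Conditions: KH, THF, 0 °C; 10, −50 °C → rt; then n-BuLi (2.5 equiv), −78 → −40 °C; H2O, −78 °C; work up and store below 20 °C, use at once
Reagents that add atoms: n-butyllithium, CCCC[Li] (lithium appears only in non-isolated 12)
Why: In this one-pot Greene ynol ether synthesis the potassium alkoxide adds anti to dichloroacetylene formed in situ from 10 to give 11, n-BuLi then effects HCl elimination and Cl/Li exchange to 12, and the water quench gives the terminal ynol ether while also erasing any furan C5 lithiation; retro-ene loss of ketene is avoided by staying cold.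

**Step 5 (key step)**
Reactants: 13 furan ynol ether
Product: 15 6-allyl-2,2-dimethyl-5-(3-methylbut-2-enyl)chroman-8-ol, via the dihydropyran-fused oxepine (valence tautomer of the C7–C8 arene oxide) 14 (not isolated)
Conditions: IPrAuNTf2 (3 mol %), CH2Cl2 (0.02 M), 4 Å MS, 0 °C → rt, 30 min
Reagents that add atoms: none
Why: In this Hashmi gold-catalysed furan–yne phenol synthesis, Au(I) activates the polarised ynol ether for 6-exo attack by furan C2, the furan opens to a dienal/gold carbene that closes to oxepine 14 ⇌ arene oxide, and the alkoxy group on C8a stabilises the cation from C7–O cleavage so that oxygen stays on the former terminal alkyne carbon, building the pentasubstituted benzene ring and the pyran ring in one atom-economical isomerisation with substituent positions fixed by the furan and no stereocentre formed.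

**Step 6**
Reactants: 16 4-bromoresorcinol; 2 prenyl bromide (1.0 equiv)
Product: 17 2-bromo-5-[(3-methylbut-2-enyl)oxy]phenol
Conditions: K2CO3 (1.1 equiv), acetone, rt → 40 °C
Reagents that add atoms: none
Why: This Williamson mono-etherification favours the hydroxyl para to bromine, because the ortho-bromo hydroxyl is shielded, O–H···Br bonded and gives the less nucleophilic phenoxide, and one equivalent of 2 limits bis-alkylation.

**Step 7**
Reactants: 15 allyl chromanol; 17 bromophenol prenyl ether
Product: 19 6-{3-[2-hydroxy-4-(3-methylbut-2-enyloxy)phenyl]propyl}-2,2-dimethyl-5-(3-methylbut-2-enyl)chroman-8-ol, via the B-[3-(chroman-6-yl)propyl]-9-BBN whose 8-OH is bound as its 9-BBN borinate 18 (not isolated)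
Conditions: 9-BBN (2.2 equiv), THF, 0 °C → rt; then 17, Pd(OAc)2 (3 mol %), SPhos (6 mol %), aq K3PO4, THF, 60 °C
Reagents that add atoms: 9-BBN-H, [H]B1C2CCCC1CCC2 (boron appears only in non-isolated 18; only H stays in 19)
Why: 9-BBN hydroborates only the monosubstituted allyl alkene (the trisubstituted prenyl groups are far slower and the phenol just consumes one equivalent), and the B-alkyl Suzuki–Miyaura coupling with an electron-rich biaryl phosphine tolerates free phenols and should outrun Pd(0) ionisation of the hindered prenyl aryl ether.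

**Step 8**
Reactants: 19 prenyl ether
Product: 21 kazinol D, via the 6-(2-methylbut-3-en-2-yl)cyclohexa-2,4-dienone tautomer of ring A 20 (not isolated)
Conditions: PhNEt2, 195 °C, sealed tube, Ar, about 2 h
Reagents that add atoms: none
Why: The [3,3]-shift of this aromatic Claisen rearrangement inverts the prenyl unit to the 1,1-dimethylallyl group and goes to C5' rather than C3', which is flanked by two oxygens and poorly accepts a quaternary carbon, after which dienone 20 tautomerises to the phenol and its transient stereocentre disappears.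

**Compound list**
1 | prop-2-yn-1-ol | C#CCO | starting material
2 | prenyl bromide | CC(C)=CCBr | starting material
3 | 6-methylhept-5-en-2-yn-1-ol | CC(C)=CCC#CCO | intermediate
4 | allylmagnesium bromide | C=CC[Mg]Br | starting material
5 | bromomagnesium (Z)-2-allyl-3-(bromomagnesio)-6-methylhepta-2,5-dien-1-olate | Br[Mg]OC/C(CC=C)=C(\[Mg]Br)CC=C(C)C | intermediate
6 | (Z)-2-allyl-3-iodo-6-methylhepta-2,5-dien-1-ol | OC/C(CC=C)=C(\I)CC=C(C)C | intermediate
7 | 2-methylpent-4-yn-2-ol | C#CCC(C)(C)O | starting material
8 | (Z)-2-allyl-7-methyl-3-(3-methylbut-2-enyl)oct-2-en-4-yne-1,7-diol | OC/C(CC=C)=C(\C#CCC(C)(C)O)CC=C(C)C | intermediate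
9 | 4-[4-allyl-3-(3-methylbut-2-enyl)furan-2-yl]-2-methylbutan-2-ol | C=CCc1coc(CCC(C)(C)O)c1CC=C(C)C | intermediate
10 | trichloroethylene | ClC=C(Cl)Cl | starting material
11 | 4-allyl-2-{3-[(E)-1,2-dichlorovinyloxy]-3-methylbutyl}-3-(3-methylbut-2-enyl)furan | C=CCc1coc(CCC(C)(C)O/C(Cl)=C\Cl)c1CC=C(C)C | intermediate
12 | lithium alkoxyacetylide of 13 | C=CCc1coc(CCC(C)(C)OC#C[Li])c1CC=C(C)C | intermediate
13 | 4-allyl-2-[3-(ethynyloxy)-3-methylbutyl]-3-(3-methylbut-2-enyl)furan | C=CCc1coc(CCC(C)(C)OC#C)c1CC=C(C)C | intermediate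
14 | dihydropyran-fused oxepine (tautomer of the C7–C8 arene oxide) | C=CCC1=COC=C2OC(C)(C)CCC2=C1CC=C(C)C | intermediate
15 | 6-allyl-2,2-dimethyl-5-(3-methylbut-2-enyl)chroman-8-ol | C=CCc1cc(O)c2OC(C)(C)CCc2c1CC=C(C)C | intermediate
16 | 4-bromoresorcinol | Oc1ccc(Br)c(O)c1 | starting material
17 | 2-bromo-5-[(3-methylbut-2-enyl)oxy]phenol | CC(C)=CCOc1ccc(Br)c(O)c1 | intermediate
18 | B-alkyl-9-BBN / O-borinate of 15 | CC(C)=CCc1c(CCCB2C3CCCC2CCC3)cc(OB2C3CCCC2CCC3)c2OC(C)(C)CCc12 | intermediate
19 | 6-{3-[2-hydroxy-4-(3-methylbut-2-enyloxy)phenyl]propyl}-2,2-dimethyl-5-(3-methylbut-2-enyl)chroman-8-ol | CC(C)=CCOc1ccc(CCCc2cc(O)c3OC(C)(C)CCc3c2CC=C(C)C)c(O)c1 | intermediate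
20 | ortho-dienone Claisen intermediate (racemic, transient) | C=CC(C)(C)C1C=C(CCCc2cc(O)c3OC(C)(C)CCc3c2CC=C(C)C)C(O)=CC1=O | intermediate
21 | kazinol D (achiral) | C=CC(C)(C)c1cc(CCCc2cc(O)c3c(c2CC=C(C)C)CCC(C)(C)O3)c(O)cc1O | target

**Total steps:** 8. **Longest linear sequence:** 7 (steps 1, 2, 3, 4, 5, 7, 8). No protecting groups are used.

**Three steps most likely to fail**

Step 5. The possible failures are:
- hydration of the tert-alkyl ynol ether;
- gold-induced loss of the tertiary alkyl group;
- addition of the product phenol to 13;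
- non-selective opening of the arene oxide, since furan C5 is unsubstituted.

The fallback builds the same two rings together by alkyne cyclotrimerisation instead of from a furan. It sets out from 2 (with 10) and comes back at 15. Cu-catalysed coupling of 2 with purchased 2-methylhex-5-yn-2-ol gives 2,9-dimethyldec-8-en-5-yn-2-ol F1. KH and 10 give its (E)-1,2-dichlorovinyl ether F2, and n-BuLi gives the lithium alkoxyacetylide F3. Quenching with chloro(isopropoxy)dimethylsilane gives the C-silylated ynol-ether diyne F4. [Rh(cod)2]BF4/BINAP-catalysed [2+2+2] cycloaddition of F4 with purchased pent-1-en-4-yne closes the arene and pyran rings at once, with the bulky silyl terminus directing the allyl group to the distal position. This gives 6-allyl-8-[isopropoxy(dimethyl)silyl]-2,2-dimethyl-5-prenylchroman F5. Tamao oxidation (H2O2, KF, KHCO3) then gives 15.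

Step 4. KH or the potassium alkoxide may isomerise the allyl/prenyl furan, and the hindered alkoxide may react sluggishly with 10. The fallback moves the ether formation ahead of furan construction. It sets out from 7 (with 10 and 6) and comes back at 11. KH and 10 convert 7 to the distillable 4-[(E)-1,2-dichlorovinyloxy]-4-methylpent-1-yne F6. Sonogashira coupling with 6 gives (Z)-2-allyl-7-[(E)-1,2-dichlorovinyloxy]-7-methyl-3-(3-methylbut-2-enyl)oct-2-en-4-yn-1-ol F7. F7 has only one free OH, so Ag(I) cyclisation can only give 11, and only the n-BuLi stage remains to be done on the furan.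

Step 8. Some C3' migration is possible, and the o-(1,1-dimethylallyl)phenol may cyclise thermally or undergo abnormal Claisen rearrangement in a late, precious intermediate. The fallback rearranges before the fragments are joined. It sets out from 17 (with 18) and comes back at 21. Thermolysis of 17 gives 4-bromo-6-(2-methylbut-3-en-2-yl)benzene-1,3-diol F8, whose regioisomers can be separated at this cheap stage. TBSCl/imidazole gives its bis(TBS) ether F9. Suzuki coupling with 18 gives 2',4'-bis-O-TBS kazinol D F10, and TBAF releases 21. This order also removes the prenyl aryl ether from the palladium step.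

**Further compounds**
F1 | step 5 | 2,9-dimethyldec-8-en-5-yn-2-ol | CC(C)=CCC#CCCC(C)(C)O
F2 | step 5 | (E)-1,2-dichlorovinyl ether of F1 | CC(C)=CCC#CCCC(C)(C)O/C(Cl)=C\Cl
F3 | step 5 | lithium alkoxyacetylide from F2 | CC(C)=CCC#CCCC(C)(C)OC#C[Li]
F4 | step 5 | isopropoxy(dimethyl)silyl ynol-ether diyne | CC(C)=CCC#CCCC(C)(C)OC#C[Si](C)(C)OC(C)C
F5 | step 5 | 6-allyl-8-[isopropoxy(dimethyl)silyl]-2,2-dimethyl-5-(3-methylbut-2-enyl)chroman | C=CCc1cc([Si](C)(C)OC(C)C)c2OC(C)(C)CCc2c1CC=C(C)C
F6 | step 4 | 4-[(E)-1,2-dichlorovinyloxy]-4-methylpent-1-yne | C#CCC(C)(C)O/C(Cl)=C\Cl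
F7 | step 4 | (Z)-2-allyl-7-[(E)-1,2-dichlorovinyloxy]-7-methyl-3-(3-methylbut-2-enyl)oct-2-en-4-yn-1-ol | OC/C(CC=C)=C(\C#CCC(C)(C)O/C(Cl)=C\Cl)CC=C(C)C
F8 | step 8 | 4-bromo-6-(2-methylbut-3-en-2-yl)benzene-1,3-diol | C=CC(C)(C)c1cc(Br)c(O)cc1O
F9 | step 8 | bis(TBS) ether of F8 | C=CC(C)(C)c1cc(Br)c(O[Si](C)(C)C(C)(C)C)cc1O[Si](C)(C)C(C)(C)C
F10 | step 8 | 2',4'-bis-O-TBS kazinol D | C=CC(C)(C)c1cc(CCCc2cc(O)c3OC(C)(C)CCc3c2CC=C(C)C)c(O[Si](C)(C)C(C)(C)C)cc1O[Si](C)(C)C(C)(C)C
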